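**Assumption:** methyl (R)-glycidate (commercial, made from L-serine) is taken as the cheap chiral starting material. The route has not been run; selectivities are predictions from analogy.

## Retrosynthetic overview

1. The exocyclic methylene comes from a ring ketone, and the ketone plus the C8–C9 side-chain bond come from an anionic oxy-Cope [3,3] rearrangement of a 3-hydroxy-1,5-diene.
2. That diene comes from γ-allylation of an α-methylene cyclohexanone with an 8-bromogeranyl unit; the pyranone (bought) is attached at C3 by Pd-allylation of the geranyl acetate terminus.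
3. The α-methylene ketone comes from (S)-2,2-dimethyl-3-methylenecyclohexanol by allylic oxidation.
4. That ring comes from Ti(III) epoxide–alkyne radical cyclisation of an (S)-epoxide built from methyl (R)-glycidate, a butynyl Grignard and MeMgBr.
5. Ring order: the carbocycle is the only ring made (Step 4); the pyranone ring is purchased. C3 is bought; C1 is set by enolate protonation under control of C3.

## Route

**Step 1**
Reactants: 1 methyl (R)-glycidate; 2 (4-bromobut-1-yn-1-yl)trimethylsilane
Product: 3 methyl (2R)-2-hydroxy-7-(trimethylsilyl)hept-6-ynoate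
Conditions: 2, Mg, THF; then CuI (10 mol %), 1, THF, −40 → −20 °C
Reagents that add atoms: none (both partners are numbered reactants)
Why: Cu-catalysed Grignard SN2 opening of the epoxide at the unsubstituted CH2 outruns ester addition at low temperature, and the purchased stereocentre is not touched.

**Step 2**
Reactants: 3
Product: 4 (3R)-2-methyl-8-(trimethylsilyl)oct-7-yne-2,3-diol
Conditions: MeMgBr (3.3 equiv), THF, 0 °C → rt
Reagents that add atoms: MeMgBr, C[Mg]Br
Why: Double Grignard addition to the ester gives the tertiary carbinol; the stereocentre is not involved.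

**Step 3**
Reactants: 4
Product: 5 (3S)-2,2-dimethyl-3-(pent-4-yn-1-yl)oxirane
Conditions: MsCl, Et3N, CH2Cl2, 0 °C; then K2CO3, MeOH, rt
Reagents that add atoms: none
Why: Selective mesylation of the secondary OH and intramolecular Williamson closure by the tertiary alkoxide inverts the carbinol carbon ((R)-diol → (S)-epoxide), while K2CO3/MeOH also removes the alkynyl TMS.

**Step 4**
Reactants: 5
Product: 6 (1S)-2,2-dimethyl-3-methylidenecyclohexan-1-ol
Conditions: Cp2TiCl2 (20 mol %), Mn, 2,4,6-collidine·HCl, THF, rt, slow addition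
Reagents that add atoms: none
Why: Nugent–RajanBabu Ti(III) epoxide opening gives the tertiary radical, which closes 6-exo-dig onto the alkyne and is reduced/protonated to the exocyclic alkene; the C–O stereocentre is never broken.

**Step 5**
Reactants: 6
Product: 7 tert-butyl{[(1S)-2,2-dimethyl-3-methylidenecyclohexyl]oxy}dimethylsilane
Conditions: TBSOTf, 2,6-lutidine, CH2Cl2, −78 → 0 °C
Reagents that add atoms: TBSOTf, CC(C)(C)[Si](C)(C)OS(=O)(=O)C(F)(F)F
Why: Silyl triflate protects the hindered neopentyl-type alcohol; the bulky OTBS is needed later to bias the enolate protonation.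

**Step 6**
Reactants: 7
Product: 8 (1RS,4S)-4-[(tert-butyldimethylsilyl)oxy]-3,3-dimethyl-2-methylidenecyclohexan-1-ol
Conditions: SeO2 (0.5 equiv), t-BuOOH, CH2Cl2, rt
Reagents that add atoms: SeO2, O=[Se]=O; t-BuOOH, CC(C)(C)OO
Why: Riley oxidation (ene, then [2,3]-sigmatropic shift) can only use the ring CH2 (the other allylic carbon is quaternary) and returns the exocyclic alkene, as in β-pinene → pinocarveol; the new carbinol configuration is irrelevant.

**Step 7**
Reactants: 8
Product: 9 (4S)-4-[(tert-butyldimethylsilyl)oxy]-3,3-dimethyl-2-methylidenecyclohexan-1-one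
Conditions: Dess–Martin periodinane, NaHCO3, CH2Cl2, 0 °C → rt; use at once
Reagents that add atoms: none
Why: Mild oxidation of the allylic alcohol gives the α-methylene ketone, which the adjacent quaternary carbon shields from dimerisation (cf. pinocarvone).

**Step 8**
Reactants: 10 geranyl acetate
Product: 11 (2E,6E)-8-hydroxy-3,7-dimethylocta-2,6-dien-1-yl acetate
Conditions: SeO2 (cat.), t-BuOOH, salicylic acid (cat.), CH2Cl2, rt; NaBH4 work-up
Reagents that add atoms: SeO2, O=[Se]=O; t-BuOOH, CC(C)(C)OO
Why: SeO2 allylic oxidation is selective for the (E)-methyl of the distal, more electron-rich trisubstituted alkene.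

**Step 9**
Reactants: 11
Product: 12 (2E,6E)-8-bromo-3,7-dimethylocta-2,6-dien-1-yl acetate
Conditions: CBr4, PPh3, CH2Cl2, 0 °C
Reagents that add atoms: CBr4, BrC(Br)(Br)Br
Why: Appel bromination of the primary allylic alcohol proceeds without transposition and tolerates the acetate.

**Step 10**
Reactants: 9; 12
Product: 13 (2E)-6-[(4S)-4-(TBSO)-1-hydroxy-3,3-dimethyl-2-methylidenecyclohexyl]-3,7-dimethylocta-2,7-dien-1-yl acetate (diastereomer mixture at ring C1 and chain C6)
Conditions: Zn dust, THF/sat. aq NH4Cl, 0 °C → rt
Reagents that add atoms: none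
Why: Barbier allylation adds the allylzinc 1,2 to the ketone through its γ-carbon (cyclic SE2′ transition state), giving the 3-hydroxy-1,5-diene; both new stereocentres are erased in Step 12.

**Step 11**
Reactants: 13; 14 4-hydroxy-6-methyl-2H-pyran-2-one
Product: 15 3-{(2E)-6-[(4S)-4-(TBSO)-1-hydroxy-3,3-dimethyl-2-methylidenecyclohexyl]-3,7-dimethylocta-2,7-dien-1-yl}-4-hydroxy-6-methyl-2H-pyran-2-one
Conditions: Pd(PPh3)4 (5 mol %), DBU, THF, 60 °C
Reagents that add atoms: none
Why: Tsuji–Trost allylation: the primary allylic acetate ionises and the soft pyronate attacks the unhindered π-allyl terminus through C3 (O-allyl isomers funnel to C-allyl under Pd(0)), keeping the 2E alkene; the tertiary alcohol is inert under basic conditions.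

**Step 12**
Reactants: 15
Product: 16 3-{(2E,6E)-9-[(1S,3S)-3-(TBSO)-2,2-dimethyl-6-oxocyclohexyl]-3,7-dimethylnona-2,6-dien-1-yl}-4-hydroxy-6-methyl-2H-pyran-2-one
Conditions: KH (4 equiv), 18-crown-6, THF, 0 °C → rt; then BHT, −78 °C; aq NH4Cl
Reagents that add atoms: none
Why: Anionic oxy-Cope [3,3] rearrangement through a chair with the chain equatorial forms the C8–C9 bond and the 6E alkene. The ring enolate is then protonated axially, anti to the pseudoaxial methyl, in the half-chair with OTBS equatorial (the other half-chair presents axial OTBS to the bulky proton donor), placing the side chain cis to OTBS.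

**Step 13**
Reactants: 16
Product: 17 3-{(2E,6E)-9-[(1R,3S)-3-(TBSO)-2,2-dimethyl-6-methylidenecyclohexyl]-3,7-dimethylnona-2,6-dien-1-yl}-4-hydroxy-6-methyl-2H-pyran-2-one
Conditions: Zn, CH2Br2, TiCl4, THF/CH2Cl2, 0 °C → rt
Reagents that add atoms: CH2Br2, BrCBr
Why: Takai–Lombardo methylenation is non-basic, so the α-stereocentre does not epimerise and the pyranone carbonyl is left alone (the descriptor changes from S to R only through CIP priorities).

**Step 14**
Reactants: 17
Product: 18 sartorypyrone D
Conditions: HF·pyridine, pyridine/THF, 0 °C → rt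
Reagents that add atoms: none
Why: Buffered fluoride removes the hindered TBS ether without isomerising the exocyclic alkene.

## Compound list

1 | methyl (2R)-oxirane-2-carboxylate | COC(=O)[C@H]1CO1 | starting material
2 | (4-bromobut-1-yn-1-yl)trimethylsilane | C[Si](C)(C)C#CCCBr | starting material
3 | methyl (2R)-2-hydroxy-7-(trimethylsilyl)hept-6-ynoate | COC(=O)[C@H](O)CCCC#C[Si](C)(C)C | intermediate
4 | (3R)-2-methyl-8-(trimethylsilyl)oct-7-yne-2,3-diol | CC(C)(O)[C@H](O)CCCC#C[Si](C)(C)C | intermediate
5 | (3S)-2,2-dimethyl-3-(pent-4-yn-1-yl)oxirane | CC1(C)O[C@H]1CCCC#C | intermediate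
6 | (1S)-2,2-dimethyl-3-methylidenecyclohexan-1-ol | C=C1CCC[C@H](O)C1(C)C | intermediate
7 | TBS ether of 6 | C=C1CCC[C@H](O[Si](C)(C)C(C)(C)C)C1(C)C | intermediate
8 | (1RS,4S)-4-(TBSO)-3,3-dimethyl-2-methylidenecyclohexan-1-ol | C=C1C(O)CC[C@H](O[Si](C)(C)C(C)(C)C)C1(C)C | intermediate
9 | (4S)-4-(TBSO)-3,3-dimethyl-2-methylidenecyclohexan-1-one | C=C1C(=O)CC[C@H](O[Si](C)(C)C(C)(C)C)C1(C)C | intermediate
10 | geranyl acetate | CC(C)=CCC/C(C)=C/COC(C)=O | starting material
11 | (2E,6E)-8-hydroxy-3,7-dimethylocta-2,6-dien-1-yl acetate | OC/C(C)=C/CC/C(C)=C/COC(C)=O | intermediate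
12 | (2E,6E)-8-bromo-3,7-dimethylocta-2,6-dien-1-yl acetate | BrC/C(C)=C/CC/C(C)=C/COC(C)=O | intermediate
13 | Barbier adduct (tertiary 3-hydroxy-1,5-diene, acetate) | C=C1C(O)(C(CC/C(C)=C/COC(C)=O)C(C)=C)CC[C@H](O[Si](C)(C)C(C)(C)C)C1(C)C | intermediate
14 | 4-hydroxy-6-methyl-2H-pyran-2-one | Cc1cc(O)cc(=O)o1 | starting material
15 | C3-allylated pyranone (oxy-Cope substrate) | C=C1C(O)(C(CC/C(C)=C/Cc2c(O)cc(C)oc2=O)C(C)=C)CC[C@H](O[Si](C)(C)C(C)(C)C)C1(C)C | intermediate
16 | ring ketone, (1S,3S)-3-(TBSO)-2,2-dimethyl-6-oxocyclohexyl | O=C1CC[C@H](O[Si](C)(C)C(C)(C)C)C(C)(C)[C@@H]1CC/C(C)=C/CC/C(C)=C/Cc1c(O)cc(C)oc1=O | intermediate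
17 | O-TBS sartorypyrone D | C=C1CC[C@H](O[Si](C)(C)C(C)(C)C)C(C)(C)[C@@H]1CC/C(C)=C/CC/C(C)=C/Cc1c(O)cc(C)oc1=O | intermediate
18 | sartorypyrone D | C=C1CC[C@H](O)C(C)(C)[C@@H]1CC/C(C)=C/CC/C(C)=C/Cc1c(O)cc(C)oc1=O | target

## Step count and risks

Total steps: 14. Longest linear sequence: 12 (Steps 1–7, then 10–14); Steps 8–9 make the side-chain bromide.

Steps most likely to fail:

1. **Step 12 (oxy-Cope and enolate protonation).** The hindered alkoxide may fragment (retro-allylation), the 6E selectivity may be incomplete, and the C1 protonation is the weakest stereocontrol in the route (the equilibrium between C1 epimers is expected to be close to 1:1, so it must be kinetic). Fallback: set C1 in a ring closure instead. Cyclise (S)-6,7-epoxygeranyl acetate with Cp2TiCl (chair transition state gives the cis C1/C3 ring with the exocyclic alkene), convert its CH2OAc to a sulfone, alkylate with the C8 allylic bromide and desulfonylate.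
2. **Step 10 (Barbier allylation).** The enone 9 is hindered and can dimerise, and reversible addition would leak to the useless linear α-adduct. Fallback: convert 12 to its pinacol allylboronate (B2pin2, Cu catalysis) and use allylboration, which can only deliver the γ-carbon through a closed transition state.
3. **Step 4 (Ti(III) 6-exo-dig cyclisation).** Reduction or β-hydride loss of the tertiary radical may compete with the slower six-membered closure. Fallback: carry the carbinol and gem-dimethyl carbons in from (R)-pantolactone and close the ring by metathesis of a vinyl ketone/allyl diene, then hydrogenate and methylenate to reach 7.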